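**Retrosynthetic overview** (upper flavan = rings A, C, B; lower flavan = rings D, F, E; usual flavan numbering)
1. The target comes from its nona-O-benzyl ether (free upper 3-OH) by one global hydrogenolysis.
2. Upper ring C is opened at C4–C4a: ring A is a phloroglucinol whose two carbons ortho to O1 are equivalent and electron-rich, and C4 is a bare CH2 beside the C3 carbinol, which is what arene attack on the CH2 end of a C3–C4 epoxide leaves behind.
3. The O1–C2 ether bond comes from Mitsunobu inversion of an anti epoxy alcohol with 3,5-bis(benzyloxy)phenol; the epoxy alcohol comes from Sharpless kinetic resolution of the aryl vinyl carbinol made from a biaryl aldehyde and vinylmagnesium bromide.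
4. The biaryl bond C6' (ring B)–C8 (ring D) comes from a Suzuki coupling of 8-bromo-penta-O-benzylepicatechin with a 2-formylarylboronate derived from 3,4-dihydroxybenzaldehyde.
5. Ring order: D, F and E arrive intact in (−)-epicatechin, ring B is joined by the Suzuki step, ring A is attached as an ether, and ring C is closed last.

Key step: step 12

Assumption: the C6'–C8 biaryl axis carries three ortho substituents and is drawn without an axial descriptor, so it is treated as not configurationally fixed; intermediates may appear as interconverting rotamers and no axial control is attempted.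
Notation: "Ar" = 4,5-bis(benzyloxy)-2-[(2R,3R)-3,5,7-tris(benzyloxy)-2-(3,4-bis(benzyloxy)phenyl)chroman-8-yl]phenyl, i.e. benzylated ring B carrying the benzylated lower flavan at its C6'.

**Step 1**
Reactants: 1 (−)-epicatechin
Product: 2 5,7,3',4'-tetra-O-benzyl-(−)-epicatechin [(2R,3R)-5,7-bis(benzyloxy)-2-(3,4-bis(benzyloxy)phenyl)chroman-3-ol]
Conditions: BnBr (4.4 equiv), K2CO3, DMF, 0 °C → rt, Ar
Reagents that add atoms: benzyl bromide, BrCc1ccccc1
Why: Williamson etherification in which carbonate deprotonates only the four phenols, so the secondary 3-hydroxyl stays free, while the mild base, low temperature and inert atmosphere limit C-benzylation and base-induced epimerisation at C2.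

**Step 2**
Reactants: 2 5,7,3',4'-tetra-O-benzyl-(−)-epicatechin
Product: 3 3,5,7,3',4'-penta-O-benzyl-(−)-epicatechin
Conditions: NaH, BnBr, n-Bu4NI (cat.), DMF, 0 °C → rt
Reagents that add atoms: benzyl bromide, BrCc1ccccc1
Why: Williamson etherification of the sodium alkoxide of the remaining secondary alcohol; with every phenol already capped no quinone methide can form, so C2 and C3 keep their configuration.

**Step 3**
Reactants: 3 3,5,7,3',4'-penta-O-benzyl-(−)-epicatechin
Product: 4 8-bromo-3,5,7,3',4'-penta-O-benzyl-(−)-epicatechin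
Conditions: NBS (1.0 equiv), CH2Cl2, −78 → 0 °C
Reagents that add atoms: N-bromosuccinimide, O=C1CCC(=O)N1Br
Why: Electrophilic aromatic bromination of the phloroglucinol-type ring D, where C8 is expected to be the more reactive of the two free positions as is usual for 5,7-di-O-alkyl flavans, and one equivalent at low temperature should stop at the monobromide.

**Step 4**
Reactants: 5 3,4-dihydroxybenzaldehyde
Product: 6 3,4-bis(benzyloxy)benzaldehyde
Conditions: BnBr, K2CO3, DMF, 60 °C
Reagents that add atoms: benzyl bromide, BrCc1ccccc1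
Why: Williamson etherification of both catechol hydroxyls under standard carbonate conditions, to which the aldehyde is inert.

**Step 5**
Reactants: 6 3,4-bis(benzyloxy)benzaldehyde
Product: 7 4,5-bis(benzyloxy)-2-bromobenzaldehyde
Conditions: Br2, NaOAc, AcOH, rt
Reagents that add atoms: bromine, BrBr
Why: Electrophilic aromatic bromination directed para to the 3-benzyloxy group (the 4-benzyloxy group is engaged in conjugation with the formyl group), which places bromine ortho to the aldehyde, while the acetate buffer removes HBr so the benzyl ethers survive.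

**Step 6**
Reactants: 7 4,5-bis(benzyloxy)-2-bromobenzaldehyde
Product: 8 4,5-bis(benzyloxy)-2-(4,4,5,5-tetramethyl-1,3,2-dioxaborolan-2-yl)benzaldehyde
Conditions: B2pin2, PdCl2(dppf) (cat.), KOAc, 1,4-dioxane, 85 °C
Reagents that add atoms: bis(pinacolato)diboron, CC1(C)OB(OC1(C)C)B1OC(C)(C)C(C)(C)O1
Why: Miyaura borylation of the aryl bromide, a reaction that tolerates the aldehyde and the benzyl ethers under the weakly basic acetate conditions.

**Step 7**
Reactants: 4 8-bromo-3,5,7,3',4'-penta-O-benzyl-(−)-epicatechin; 8 4,5-bis(benzyloxy)-2-(4,4,5,5-tetramethyl-1,3,2-dioxaborolan-2-yl)benzaldehyde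
Product: 9 biaryl aldehyde Ar–CHO [4,5-bis(benzyloxy)-2-(penta-O-benzylepicatechin-8-yl)benzaldehyde]
Conditions: Pd(OAc)2 (cat.), SPhos, K3PO4, toluene/H2O, 90 °C
Reagents that add atoms: none
Why: Suzuki–Miyaura coupling forming the C6'–C8 biaryl bond, with the bulky electron-rich biarylphosphine chosen because the bromide is electron-rich and flanked by two oxygen substituents; the flavan stereocentres are remote and untouched.

**Step 8**
Reactants: 9 biaryl aldehyde Ar–CHO; 10 vinylmagnesium bromide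
Product: 11 1-Ar-prop-2-en-1-ol, obtained as a mixture of both carbinol epimers
Conditions: THF, −78 → 0 °C; then H2O
Reagents that add atoms: none
Why: Grignard 1,2-addition to the aryl aldehyde; no useful facial bias is expected from the remote flavan stereocentres, so both epimers should form and the carbinol centre is sorted out in step 9.

**Step 9**
Reactants: 11 1-Ar-prop-2-en-1-ol (epimer mixture)
Product: 12 anti epoxy alcohol (S)-Ar[(2R)-oxiran-2-yl]methanol
Conditions: Ti(OiPr)4, L-(+)-diisopropyl tartrate, t-BuOOH (0.55 equiv relative to 11), 4 Å molecular sieves, CH2Cl2, −20 °C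
Reagents that add atoms: tert-butyl hydroperoxide, CC(C)(C)OO
Why: Sharpless kinetic resolution, in which the titanium L-(+)-tartrate complex epoxidises the (R)-carbinol epimer much faster than the (S) epimer and with anti (erythro) selectivity, the face of the vinyl group being chosen by the tartrate so that the new oxirane centre is (R) and the product carbinol is named (S) because oxiranyl now outranks aryl; the slow (S) epimer stays as allylic alcohol and is removed by chromatography.

**Step 10**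
Reactants: 13 phloroglucinol
Product: 14 3,5-bis(benzyloxy)phenol
Conditions: BnBr (2.0 equiv), K2CO3, DMF, 0 °C → rt
Reagents that add atoms: benzyl bromide, BrCc1ccccc1
Why: Williamson etherification run with two equivalents of benzyl bromide as a statistical dibenzylation, from which the symmetric dibenzyl ether is separated from mono- and tribenzyl ethers by chromatography.

**Step 11**
Reactants: 12 anti epoxy alcohol; 14 3,5-bis(benzyloxy)phenol
Product: 15 aryl ether epoxide (2R)-2-[(R)-Ar(3,5-bis(benzyloxy)phenoxy)methyl]oxirane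
Conditions: PPh3, DIAD, toluene, 0 °C → rt
Reagents that add atoms: none
Why: Mitsunobu reaction in which the phenoxide displaces the alkoxyphosphonium group by SN2 with inversion of the carbinol from (S) to (R), turning the anti epoxy alcohol into the O1/O3 syn (threo) ether that maps onto a 2,3-cis flavan, while the neutral conditions leave the epoxide intact and the adjacent oxirane disfavours ionisation.

**Step 12**
Reactants: 15 aryl ether epoxide
Product: 16 nona-O-benzyl target with free upper 3-hydroxyl [(2R,3R)-5,7-bis(benzyloxy)-2-Ar-chroman-3-ol]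
Conditions: (CF3)2CHOH/CH2Cl2 (4:1), high dilution, 0 °C → rt
Reagents that add atoms: none
Why: Hydrogen bonding from the fluoroalcohol polarises the C4–O bond of the terminal epoxide, a ring A carbon ortho to O1 (activated by three oxygen substituents) attacks the primary carbon C4 in an SN2-like Friedel–Crafts alkylation, and loss of a proton from the arenium ion restores aromaticity and leaves the C3 oxygen as the free hydroxyl. The closest known reaction type is the fluoroalcohol- or Lewis-acid-promoted epoxy-arene cyclisation of aryl glycidyl ethers to chroman-3-ols. Ring C closes in the 6-endo-tet mode through the new C4–C4a bond. No stereocentre is created, since no bond to C2 or C3 is broken, so the relative configuration fixed in steps 9 and 11 should appear unchanged as the 2,3-cis flavan-3-ol. The step needs attack at C4 instead of 5-exo attack at C3 and no ionisation of the benzylic C2–O1 bond; the unhindered primary terminus, the poor π overlap available to an arene in a five-membered closure, the inductive effect of the neighbouring oxygens and the absence of strong acid should secure this, and because the two ortho carbons of ring A are equivalent and the para carbon cannot reach, only one chroman can form.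

**Step 13**
Reactants: 16 nona-O-benzyl target
Product: 17 target, (2R,3R)-2-{2-[(2R,3R)-2-(3,4-dihydroxyphenyl)-3,5,7-trihydroxychroman-8-yl]-4,5-dihydroxyphenyl}chroman-3,5,7-triol
Conditions: H2 (1 atm), Pd(OH)2/C, THF/MeOH, rt
Reagents that add atoms: none
Why: Catalytic hydrogenolysis of the nine benzyl ethers over Pd(OH)2 on carbon under neutral conditions, which should leave the flavan C2–O1 bonds and all four stereocentres untouched.

**Compound list**
1 | (−)-epicatechin | Oc1cc(O)c2c(c1)O[C@H](c1ccc(O)c(O)c1)[C@H](O)C2 | starting material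
2 | 5,7,3',4'-tetra-O-benzyl-(−)-epicatechin | c1ccccc1COc1cc(OCc2ccccc2)c2c(c1)O[C@H](c1ccc(OCc3ccccc3)c(OCc3ccccc3)c1)[C@H](O)C2 | intermediate
3 | 3,5,7,3',4'-penta-O-benzyl-(−)-epicatechin | c1ccccc1COc1cc(OCc2ccccc2)c2c(c1)O[C@H](c1ccc(OCc3ccccc3)c(OCc3ccccc3)c1)[C@H](OCc1ccccc1)C2 | intermediate
4 | 8-bromo-3,5,7,3',4'-penta-O-benzyl-(−)-epicatechin | c1ccccc1COc1cc(OCc2ccccc2)c2c(c1Br)O[C@H](c1ccc(OCc3ccccc3)c(OCc3ccccc3)c1)[C@H](OCc1ccccc1)C2 | intermediate
5 | 3,4-dihydroxybenzaldehyde | O=Cc1ccc(O)c(O)c1 | starting material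
6 | 3,4-bis(benzyloxy)benzaldehyde | O=Cc1ccc(OCc2ccccc2)c(OCc2ccccc2)c1 | intermediate
7 | 4,5-bis(benzyloxy)-2-bromobenzaldehyde | O=Cc1cc(OCc2ccccc2)c(OCc2ccccc2)cc1Br | intermediate
8 | 4,5-bis(benzyloxy)-2-(4,4,5,5-tetramethyl-1,3,2-dioxaborolan-2-yl)benzaldehyde | O=Cc1cc(OCc2ccccc2)c(OCc2ccccc2)cc1B1OC(C)(C)C(C)(C)O1 | intermediate
9 | biaryl aldehyde Ar–CHO | O=Cc1cc(OCc2ccccc2)c(OCc2ccccc2)cc1-c1c(OCc2ccccc2)cc(OCc2ccccc2)c2c1O[C@H](c1ccc(OCc3ccccc3)c(OCc3ccccc3)c1)[C@H](OCc1ccccc1)C2 | intermediate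
10 | vinylmagnesium bromide | C=C[Mg]Br | starting material
11 | 1-Ar-prop-2-en-1-ol, both carbinol epimers (carbinol centre left undefined) | C=CC(O)c1cc(OCc2ccccc2)c(OCc2ccccc2)cc1-c1c(OCc2ccccc2)cc(OCc2ccccc2)c2c1O[C@H](c1ccc(OCc3ccccc3)c(OCc3ccccc3)c1)[C@H](OCc1ccccc1)C2 | intermediate
12 | anti epoxy alcohol (S)-Ar[(2R)-oxiran-2-yl]methanol | O[C@@H](c1cc(OCc2ccccc2)c(OCc2ccccc2)cc1-c1c(OCc2ccccc2)cc(OCc2ccccc2)c2c1O[C@H](c1ccc(OCc3ccccc3)c(OCc3ccccc3)c1)[C@H](OCc1ccccc1)C2)[C@H]1CO1 | intermediate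
13 | phloroglucinol | Oc1cc(O)cc(O)c1 | starting material
14 | 3,5-bis(benzyloxy)phenol | Oc1cc(OCc2ccccc2)cc(OCc2ccccc2)c1 | intermediate
15 | aryl ether epoxide (2R)-2-[(R)-Ar(3,5-bis(benzyloxy)phenoxy)methyl]oxirane | c1ccccc1COc1cc(OCc2ccccc2)cc(c1)O[C@H](c1cc(OCc2ccccc2)c(OCc2ccccc2)cc1-c1c(OCc2ccccc2)cc(OCc2ccccc2)c2c1O[C@H](c1ccc(OCc3ccccc3)c(OCc3ccccc3)c1)[C@H](OCc1ccccc1)C2)[C@H]1CO1 | intermediate
16 | nona-O-benzyl target with free upper 3-hydroxyl | c1ccccc1COc1cc(OCc2ccccc2)c2c(c1)O[C@H](c1cc(OCc3ccccc3)c(OCc3ccccc3)cc1-c1c(OCc3ccccc3)cc(OCc3ccccc3)c3c1O[C@H](c1ccc(OCc4ccccc4)c(OCc4ccccc4)c1)[C@H](OCc1ccccc1)C3)[C@H](O)C2 | intermediate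
17 | target CNP0353739.3 | Oc1cc(O)c2c(c1)O[C@H](c1cc(O)c(O)cc1-c1c(O)cc(O)c3c1O[C@H](c1ccc(O)c(O)c1)[C@H](O)C3)[C@H](O)C2 | target

**Step count**
Total: 13 steps. Longest linear sequence: 9 steps (1 → 2 → 3 → 4 → 9 → 11 → 12 → 15 → 16 → 17; the branch from 5 through 6, 7, 8 is equally long).

**Steps most likely to fail**

Step 12. The ionising fluoroalcohol may heterolyse the benzylic C2–O1 bond (loss of the ring A phenol or scrambling of C2), or attack at the unactivated primary carbon may be so slow that solvolytic opening of the epoxide takes over. The fallback sets out from 12 and returns at 16, and replaces the Friedel–Crafts closure by an anionic Parham cycloalkylation. Phenol 14 is brominated with N-bromosuccinimide (CH2Cl2, −78 °C) to 2-bromo-3,5-bis(benzyloxy)phenol F1, separated from its 4-bromo isomer. F1 takes the place of 14 in the Mitsunobu reaction with 12 (PPh3, DIAD, toluene) and gives the bromoaryl ether epoxide F2. MgBr2·OEt2 (Et2O, 0 °C) opens the epoxide at its terminal carbon to the bromohydrin F3, and the secondary hydroxyl is silylated (t-BuMe2SiOTf, 2,6-lutidine, CH2Cl2) to the silyl ether F4. n-BuLi (THF, −100 → −78 °C) then effects bromine–lithium exchange on ring A, and the aryllithium displaces the primary bromide in a 6-exo-tet closure to the 3-O-silyl nona-O-benzyl flavan F5. n-Bu4NF (THF) frees the hydroxyl and gives 16.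

Step 11. A partly ionic pathway at the electron-rich, hindered benzylic carbinol may erode the inversion at C2, or the ambident phenol may be alkylated on carbon, or elimination may compete. The fallback sets out from 9 and returns at 15, and makes the ether bond by epoxide opening instead of displacement of an activated alcohol. Still–Gennari olefination of 9 [(CF3CH2O)2P(O)CH2CO2Me, KN(SiMe3)2, 18-crown-6, THF, −78 °C] gives the (Z)-methyl enoate F6, and i-Bu2AlH (CH2Cl2, −78 °C) reduces it to the (Z)-allylic alcohol F7. Sharpless epoxidation with D-(−)-diisopropyl tartrate [Ti(OiPr)4, t-BuOOH, 4 Å sieves, CH2Cl2, −20 °C] gives the cis-(2R,3S)-epoxy alcohol F8. The sodium salt of 14 (NaOH, H2O/1,4-dioxane, 70 °C) opens F8 at the benzylic carbon with inversion to the threo aryloxy diol F9. Selective sulfonylation of the primary hydroxyl (TsCl, Bu2SnO cat., Et3N, CH2Cl2) gives the monotosylate F10, and K2CO3 in MeOH closes the terminal epoxide to 15.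

Step 9. Epoxidation of a terminal vinyl group next to the bulky ortho-biaryl carbinol may be slow and discriminate poorly between the epimers, and the titanium reagent may open the acid-sensitive epoxy alcohol during the long reaction time. The fallback sets out from 9 and returns at 12, and replaces the resolution by a reagent-controlled epoxidation of an (E)-allylic alcohol. Horner–Wadsworth–Emmons reaction of 9 with triethyl phosphonoacetate (NaH, THF) gives the (E)-ethyl enoate F11, and i-Bu2AlH (CH2Cl2, −78 °C) reduces it to the (E)-allylic alcohol F12. Sharpless asymmetric epoxidation with D-(−)-diisopropyl tartrate, a fast and highly face-selective reaction for (E)-3-aryl allylic alcohols, gives the trans-(2R,3R)-epoxy alcohol F13. Ti(OiPr)4-mediated opening with benzoic acid at the benzylic carbon (inversion) gives the erythro benzoate diol F14, and monotosylation of the primary hydroxyl (TsCl, Bu2SnO cat., Et3N) gives the tosylate F15. Brief treatment with K2CO3 in MeOH at 0 °C closes the terminal epoxide and removes the benzoate to give 12; the exposure is kept short to avoid Payne rearrangement.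

**Further compounds**
F1 | step 12 | 2-bromo-3,5-bis(benzyloxy)phenol | Oc1cc(OCc2ccccc2)cc(OCc2ccccc2)c1Br
F2 | step 12 | bromoaryl ether epoxide, (2R)-2-[(R)-Ar(2-bromo-3,5-bis(benzyloxy)phenoxy)methyl]oxirane | Brc1c(OCc2ccccc2)cc(OCc2ccccc2)cc1O[C@H](c1cc(OCc2ccccc2)c(OCc2ccccc2)cc1-c1c(OCc2ccccc2)cc(OCc2ccccc2)c2c1O[C@H](c1ccc(OCc3ccccc3)c(OCc3ccccc3)c1)[C@H](OCc1ccccc1)C2)[C@H]1CO1
F3 | step 12 | bromohydrin, (1R,2S)-1-Ar-3-bromo-1-(2-bromo-3,5-bis(benzyloxy)phenoxy)propan-2-ol | Brc1c(OCc2ccccc2)cc(OCc2ccccc2)cc1O[C@H](c1cc(OCc2ccccc2)c(OCc2ccccc2)cc1-c1c(OCc2ccccc2)cc(OCc2ccccc2)c2c1O[C@H](c1ccc(OCc3ccccc3)c(OCc3ccccc3)c1)[C@H](OCc1ccccc1)C2)[C@H](O)CBr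
F4 | step 12 | tert-butyldimethylsilyl ether of bromohydrin F3 | Brc1c(OCc2ccccc2)cc(OCc2ccccc2)cc1O[C@H](c1cc(OCc2ccccc2)c(OCc2ccccc2)cc1-c1c(OCc2ccccc2)cc(OCc2ccccc2)c2c1O[C@H](c1ccc(OCc3ccccc3)c(OCc3ccccc3)c1)[C@H](OCc1ccccc1)C2)[C@H](O[Si](C)(C)C(C)(C)C)CBr
F5 | step 12 | 3-O-tert-butyldimethylsilyl ether of 16 | c1ccccc1COc1cc(OCc2ccccc2)c2c(c1)O[C@H](c1cc(OCc3ccccc3)c(OCc3ccccc3)cc1-c1c(OCc3ccccc3)cc(OCc3ccccc3)c3c1O[C@H](c1ccc(OCc4ccccc4)c(OCc4ccccc4)c1)[C@H](OCc1ccccc1)C3)[C@H](O[Si](C)(C)C(C)(C)C)C2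
F6 | step 11 | methyl (Z)-3-Ar-prop-2-enoate | COC(=O)/C=C\c1cc(OCc2ccccc2)c(OCc2ccccc2)cc1-c1c(OCc2ccccc2)cc(OCc2ccccc2)c2c1O[C@H](c1ccc(OCc3ccccc3)c(OCc3ccccc3)c1)[C@H](OCc1ccccc1)C2
F7 | step 11 | (Z)-3-Ar-prop-2-en-1-ol | OC/C=C\c1cc(OCc2ccccc2)c(OCc2ccccc2)cc1-c1c(OCc2ccccc2)cc(OCc2ccccc2)c2c1O[C@H](c1ccc(OCc3ccccc3)c(OCc3ccccc3)c1)[C@H](OCc1ccccc1)C2
F8 | step 11 | cis-epoxy alcohol, [(2R,3S)-3-Ar-oxiran-2-yl]methanol | OC[C@H]1O[C@H]1c1cc(OCc2ccccc2)c(OCc2ccccc2)cc1-c1c(OCc2ccccc2)cc(OCc2ccccc2)c2c1O[C@H](c1ccc(OCc3ccccc3)c(OCc3ccccc3)c1)[C@H](OCc1ccccc1)C2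
F9 | step 11 | threo aryloxy diol, (2R,3R)-3-Ar-3-(3,5-bis(benzyloxy)phenoxy)propane-1,2-diol | c1ccccc1COc1cc(OCc2ccccc2)cc(c1)O[C@H](c1cc(OCc2ccccc2)c(OCc2ccccc2)cc1-c1c(OCc2ccccc2)cc(OCc2ccccc2)c2c1O[C@H](c1ccc(OCc3ccccc3)c(OCc3ccccc3)c1)[C@H](OCc1ccccc1)C2)[C@H](O)CO
F10 | step 11 | primary monotosylate of diol F9 | c1ccccc1COc1cc(OCc2ccccc2)cc(c1)O[C@H](c1cc(OCc2ccccc2)c(OCc2ccccc2)cc1-c1c(OCc2ccccc2)cc(OCc2ccccc2)c2c1O[C@H](c1ccc(OCc3ccccc3)c(OCc3ccccc3)c1)[C@H](OCc1ccccc1)C2)[C@H](O)COS(=O)(=O)c1ccc(C)cc1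
F11 | step 9 | ethyl (E)-3-Ar-prop-2-enoate | CCOC(=O)/C=C/c1cc(OCc2ccccc2)c(OCc2ccccc2)cc1-c1c(OCc2ccccc2)cc(OCc2ccccc2)c2c1O[C@H](c1ccc(OCc3ccccc3)c(OCc3ccccc3)c1)[C@H](OCc1ccccc1)C2
F12 | step 9 | (E)-3-Ar-prop-2-en-1-ol | OC/C=C/c1cc(OCc2ccccc2)c(OCc2ccccc2)cc1-c1c(OCc2ccccc2)cc(OCc2ccccc2)c2c1O[C@H](c1ccc(OCc3ccccc3)c(OCc3ccccc3)c1)[C@H](OCc1ccccc1)C2
F13 | step 9 | trans-epoxy alcohol, [(2R,3R)-3-Ar-oxiran-2-yl]methanol | OC[C@H]1O[C@@H]1c1cc(OCc2ccccc2)c(OCc2ccccc2)cc1-c1c(OCc2ccccc2)cc(OCc2ccccc2)c2c1O[C@H](c1ccc(OCc3ccccc3)c(OCc3ccccc3)c1)[C@H](OCc1ccccc1)C2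
F14 | step 9 | erythro benzoate diol, (1S,2R)-1-Ar-2,3-dihydroxypropyl benzoate | O=C(c1ccccc1)O[C@@H](c1cc(OCc2ccccc2)c(OCc2ccccc2)cc1-c1c(OCc2ccccc2)cc(OCc2ccccc2)c2c1O[C@H](c1ccc(OCc3ccccc3)c(OCc3ccccc3)c1)[C@H](OCc1ccccc1)C2)[C@H](O)CO
F15 | step 9 | primary monotosylate of benzoate diol F14 | O=C(c1ccccc1)O[C@@H](c1cc(OCc2ccccc2)c(OCc2ccccc2)cc1-c1c(OCc2ccccc2)cc(OCc2ccccc2)c2c1O[C@H](c1ccc(OCc3ccccc3)c(OCc3ccccc3)c1)[C@H](OCc1ccccc1)C2)[C@H](O)COS(=O)(=O)c1ccc(C)cc1
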